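The product of the birch run climbs almost straight, to 18.4% after 25.0 h, and the birch run is the same flask we are asked about.

- birch: starting material 0.082 M; second substrate 1.05 equiv; enzyme 0.05 mol%; impurity 9.6 µM; the very flask that is asked about, followed so far
- flask: starting material 0.082 M; second substrate 1.05 equiv; enzyme 0.05 mol%; impurity 9.6 µM

- birch (time / h: product / %): 1.33: 0.6; 4.00: 3.0; 6.00: 4.7; 10.0: 8.8; 15.0: 10.5; 20.0: 15.6; 25.0: 18.4

(scatter of a reading: 0.5 percentage points)

- factor on the rate of making product when 20% of the starting material are converted if second substrate is charged twice over
- factor on the rate when 20% of the starting material are converted if enzyme is charged at 0.5 mol% instead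

- no earlier run changes the charge of enzyme; that part of a forecast is a guess
- no earlier run changes the charge of second substrate; that part of a forecast is a guess

Counted as turnovers, that last reading is 368 per enzyme charged. A single charge of enzyme, however, cannot show how many enzymes did the turning. The impurity is hardly any of the starting material, yet it stands at a quarter of the enzyme charge of 41.0 µM. So we count it against the enzyme, and we name the working enzyme, the enzyme charged less the impurity charged, 31.4 µM.

Two extreme flasks can be reckoned in the head for the larger charge of enzyme:

impurity innocent: factor = 10.0

impurity takes one enzyme each: factor = (410 µM − 9.6 µM) / 31.4 µM = 12.8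

The first reckoning gives the impurity none of the enzyme and the second gives it an enzyme for each impurity charged, while a loss of enzyme by any other road stands in neither, so we expect the answer near this range without holding it as a bound. We commit to the upper end, as a judgement that these readings do not test.

The forecast stands lower, at 11 (9 to 13.5), with 1.1 (1 to 1.5) for the second substrate. In its words: “The rate should scale with active enzyme.”

The flask gives 13.0 for the enzyme, slightly above our 12.8, and 1.06 for the second substrate.

    ternary complex → enzyme + product (k = 0.380 min⁻¹)
    second substrate + starting complex ⇌ ternary complex (K = 220 M⁻¹, k = 1400 M⁻¹ min⁻¹)
    starting material + enzyme ⇌ starting complex (K = 24.0 M⁻¹, k = 78.0 M⁻¹ min⁻¹)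
    enzyme → spent catalyst B (k = 1.40 × 10⁻⁴ min⁻¹)
    enzyme + impurity → spent catalyst A (k = 11000 M⁻¹ min⁻¹)

When 20% of the starting material are converted in this flask, spent catalyst A holds 23.4% of the catalyst and spent catalyst B holds 1.50%, so the form made from the impurity stands well above the other. The working enzyme had set aside 23.4% of the charge. For a further flask with twice the enzyme, the working enzyme gives a factor on the time to that conversion of 31.4 µM / (82.0 µM − 9.6 µM) = 0.434, and that run stores 0.432.

The numbers in the tables stem from a simulated flask with constants of no real substance; the scatter is artificial.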